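All constants were chosen freely; the run is a simulation.

Count the catalyst.

the same everywhere: free catalyst 2.5 µM
- amber: substrate 0.50 mM; reagent 0.650 mM; time 15 s; a closed flask charged with all of it at once and left for 15 s
- grey: substrate 0.50 mM (fed, over 15.0 s); reagent 0.650 mM; time 15 s; all but substrate at the start; substrate goes in evenly over 15.0 s, the run ends at 15 s
- green: substrate 0.50 mM; reagent 0.650 mM; a single well-mixed tank run continuously and read at steady state, 15 s in it on average
- violet: substrate 0.50 mM; reagent 0.650 mM (fed, over 15.0 s); time 15 s; a stirred flask in which reagent is dosed at a steady rate over 15.0 s without added volume, worked up at 15 s

    substrate + free catalyst → catalyst intermediate A (k1 = 59500 L mol⁻¹ s⁻¹)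
    catalyst intermediate A → catalyst intermediate B (k2 = 41.6 s⁻¹)
    reagent + catalyst intermediate B → catalyst intermediate C (k3 = 5.61 × 10⁵ L mol⁻¹ s⁻¹)
    catalyst intermediate C ⇌ free catalyst + target (K4 = 2.33 × 10⁻⁴ M, k4 = 756 s⁻¹)
    free catalyst → spent catalyst (k5 = 6.68 × 10⁻⁵ s⁻¹)

- the set-up with the highest amount of target at the outlet or at the end, in percent of the substrate put in ("none" if the first two lie within 2 percentage points) (amber / grey / green / violet / none)
- amount of target at the outlet or at the end, in percent of the substrate put in, amber
- amount of target at the outlet or at the end, in percent of the substrate put in, grey
- amount of target at the outlet or at the end, in percent of the substrate put in, green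
- amount of target at the outlet or at the end, in percent of the substrate put in, violet

- the stated concentrations are those of everything mixed, before any reaction; amounts are the same in each set-up
- the feed brings no volume worth counting
- run time (amber): 15 s

- Start from the bench rule: treat substrate as pseudo-first-order with the catalyst staying free. Amber's substrate then has a half-life of 4.7 s, and the rule promises 89.3% target in 15 s.
- Find the border with two ratios, each a bound form per free catalyst. Binding rate at full substrate over the constant of catalyst intermediate A's step gives 0.715 for that intermediate. The whole charge as target, over the equilibrium constant of the release of target from catalyst intermediate C, gives 2.15 for catalyst intermediate C.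
- Read the border: the rule needs both ratios far below one, but the second stands above one, so drop the rule for amber.
- Drop catalyst intermediate B from amber's count, since its ratio of 0.0816, with both charges full, is smaller than the first.
- Replace the curve by its mean: put half the charge as substrate and half as target, which halves both ratios. Call one over (one plus both halved ratios) φ: 41.1%, the mean free share of the catalyst.
- Slow the rule by φ: my amber figure becomes 60.1%, lower than the forecast's.
- Size the error: the reckoned share is 58.3% with the whole charge as substrate and 31.8% with the whole charge as target. Those ends give amber 72.8% and 50.8%.
- Set the forecast beside it: amber best, with amber 61.5%, grey 41.5%, green 47% and violet 57%, on the ground that “the rate depends strongly on keeping substrate concentration high from the start”.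
- Read the result: amber is best, with amber 61.5%, grey 41.2%, green 47.1% and violet 56.9%. Amber's free catalyst stands at 41.9% of the catalyst charged after 7.50 s, beside φ of 41.1%. Carry φ to green, whose outlet lies near the midpoint: with x as binding rate at φ times the mean stay, x over one plus x gives 47.9%. Amber's shortfall has two parts acting together, the reverse step of free catalyst plus target and the time given. Without that reverse step amber reaches 78.5%, and left ten times as long it reaches 99.6%.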